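**Plan**

- Retrosynthesis: ring A is opened at C4a–C5 (retro-electrocyclisation) to a 4-(pyranon-2-yl)-3,4-dimethoxycyclobutenone. The C8–C8a bond is then cut to a 6-metallated pyranone and methyl semisquarate.
- The pyranone is unravelled at O1–C8a and C4a–C8a (one-carbon amide acetal), at C3–C4 (C-acetylation) and at C2–C1' (Friedel–Crafts).
- Forward: ring B is bought, ring C (the 4-pyranone) is built on it, the four-carbon squarate unit is attached at the carbon next to the ring oxygen, and ring A closes last.
- Ring A carries 5-OH para to 8-OMe with 7-OMe and 6-H between. A 4-substituted 3,4-dimethoxycyclobut-2-enone holds exactly this pattern (C1=O becomes C5–OH, C2–H becomes C6, C3–OMe becomes C7, C4–OMe becomes C8).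
- Stereochemistry: the target has no stereogenic element, so none has to be set.

Key step: step 8

Remark: the target SMILES contains no stereocentre, axis or configured double bond, so it defines the compound completely and no enantiocontrol is needed. The tetrahedral carbons met on the way (the carbinol carbon of the cyclobutenones, the transient ring-fusion CH) are racemic and are erased in the last step.

**Route**

Step 1
Reactants: 1 1,3-dimethoxybenzene; 2 methoxyacetyl chloride
Product: 3 1-(2,4-dimethoxyphenyl)-2-methoxyethan-1-one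
Conditions: AlCl3 (1.1 equiv), CH2Cl2, 0 °C
Reagents that add atoms: none
Why: Friedel–Crafts acylation should take place at C4 of the arene, para to one methoxy group and ortho to the other and less hindered than C2, and 0 °C with near-stoichiometric AlCl3 avoids ortho-demethylation.

Step 2
Reactants: 3 1-(2,4-dimethoxyphenyl)-2-methoxyethan-1-one
Product: 4 1-(2,4-dimethoxyphenyl)-2-methoxybutane-1,3-dione (racemic, enolisable)
Conditions: MgBr2·OEt2, i-Pr2NEt, AcCl, CH2Cl2, rt
Reagents that add atoms: acetyl chloride, CC(=O)Cl
Why: Soft enolisation (magnesium chelate of the α-methoxy ketone, amine base) followed by Claisen-type C-acylation with an acid chloride is established for aryl ketones, and 3 has only one enolisable carbon.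

Step 3
Reactants: 4 1-(2,4-dimethoxyphenyl)-2-methoxybutane-1,3-dione
Product: 6 2-(2,4-dimethoxyphenyl)-3-methoxy-4H-pyran-4-one, via enaminone 5 (not isolated)
Conditions: Me2NCH(OMe)2, PhMe, 90 °C; then AcOH, 80 °C
Reagents that add atoms: N,N-dimethylformamide dimethyl acetal, COC(OC)N(C)C
Why: The amide acetal can condense only at the acetyl CH3 (the central carbon carries a single hydrogen), and the enol oxygen of the aroyl group then adds to the enaminone β-carbon and expels dimethylamine, the standard enaminone cyclisation to 4-pyranones.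

Step 4
Reactants: 6 2-(2,4-dimethoxyphenyl)-3-methoxy-4H-pyran-4-one
Product: 8 2-(2,4-dimethoxyphenyl)-6-iodo-3-methoxy-4H-pyran-4-one, via diorganozinc 7 (not isolated)
Conditions: TMP2Zn·2MgCl2·2LiCl (0.6 equiv), THF, −30 °C; then I2, −30 °C to rt
Reagents that add atoms: iodine, II
Why: Directed zincation with a TMP-zinc amide in the presence of MgCl2 should remove the CH next to the ring oxygen, as in chromone-type 4-pyranones where the Lewis acid on the carbonyl makes this conjugate position the most acidic; the covalent C–Zn bond does not ring-open and iodolysis fixes the site in an isolable alkenyl iodide.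

Step 5
Reactants: 9 dimethyl squarate
Product: 11 3-methoxycyclobut-3-ene-1,2-dione, via hydroxycyclobutenone 10 (not isolated)
Conditions: LiAlH(Ot-Bu)3, THF, −78 to −20 °C, dilute HCl work-up; then conc. HCl (cat.), CH2Cl2, rt
Reagents that add atoms: water, O
Why: Mono-reduction of a dialkyl squarate with a hindered alkoxyaluminium hydride, then acid-promoted allylic transposition and hydrolysis of the carbinol with loss of the alcohol, is the known entry to alkyl semisquarates.

Step 6
Reactants: 8 2-(2,4-dimethoxyphenyl)-6-iodo-3-methoxy-4H-pyran-4-one; 11 3-methoxycyclobut-3-ene-1,2-dione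
Product: 13 4-[6-(2,4-dimethoxyphenyl)-5-methoxy-4-oxo-4H-pyran-2-yl]-4-hydroxy-3-methoxycyclobut-2-en-1-one (racemic), via pyranonylmagnesium chloride 12 (not isolated)
Conditions: i-PrMgCl·LiCl, THF, −78 °C; then 11, −78 °C; cold sat. aq. NH4Cl
Reagents that add atoms: none
Why: Iodine–magnesium exchange of β-iodo enones and enoates with i-PrMgCl·LiCl at −78 °C should outrun carbonyl addition, and the alkenyl Grignard reagent should add 1,2 to the ketone-like C2 carbonyl of 11 (C1 is deactivated as a vinylogous ester), as organometallics do with 3-alkoxycyclobutenediones; the new quaternary centre is racemic and is erased in step 8.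

Step 7
Reactants: 13 4-[6-(2,4-dimethoxyphenyl)-5-methoxy-4-oxo-4H-pyran-2-yl]-4-hydroxy-3-methoxycyclobut-2-en-1-one
Product: 14 4-[6-(2,4-dimethoxyphenyl)-5-methoxy-4-oxo-4H-pyran-2-yl]-3,4-dimethoxycyclobut-2-en-1-one (racemic)
Conditions: MeI, Ag2O, MeCN, rt, dark
Reagents that add atoms: iodomethane, CI
Why: Purdie methylation (MeI/Ag2O) etherifies tertiary 4-hydroxycyclobutenones without a strong base that would open the ring, and it writes the future 8-methoxy group into the precursor.

Step 8
Reactants: 14 4-[6-(2,4-dimethoxyphenyl)-5-methoxy-4-oxo-4H-pyran-2-yl]-3,4-dimethoxycyclobut-2-en-1-one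
Product: 17 5-hydroxy-3,7,8,2',4'-pentamethoxyflavone, via dienylketene 15 (not isolated), via cyclohexadienone 16 (not isolated)
Conditions: degassed PhMe (0.01 M), 110 °C (p-xylene, 138 °C if sluggish)
Reagents that add atoms: none
Why: Proposed new method: at 110 °C the cyclobutenone should open by conrotatory 4π-electrocyclic cleavage of C1–C4 to the (Z)-dienylketene 15, whose electrophilic ketene carbon then bonds to pyranone C5 in a thermal 6π-electrocyclisation to the 4a-H dienone 16, and enolisation of that β-diketone-type CH gives the chelated 5-hydroxyl. The closest known reaction type is the Moore ring expansion of 4-aryl-, 4-heteroaryl- and 4-alkenyl-4-alkoxycyclobutenones to hydroquinone monoethers; a 4-oxo-4H-pyran-2-yl group has not served as the 2π partner, but its C5 is the β-carbon of an enol ether and the site at which 4-pyranones take up electrophiles, so it is polarity-matched to the ketene. Ring A is the only ring closed, by disrotatory 6π-electrocyclisation that forms C4a–C5. No stereocentre is created: C4 of 14 becomes sp2 C8 and the C4a–H centre of 16 is lost on tautomerisation. The step needs torquoselective opening, which the 4-methoxy donor secures by rotating outward so that the pyranonyl group turns inward, cis to the ketene; closure can then engage only C5, because the other neighbour of the attachment carbon is the ring oxygen, whose reversible addition to the ketene leads nowhere. High dilution and exclusion of air and water keep the ketene from dimerising or acylating the product phenol.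

**Compound list**

1 | 1,3-dimethoxybenzene | COc1cccc(OC)c1 | starting material
2 | methoxyacetyl chloride | COCC(=O)Cl | starting material
3 | 1-(2,4-dimethoxyphenyl)-2-methoxyethan-1-one | COCC(=O)c1ccc(OC)cc1OC | intermediate
4 | 1-(2,4-dimethoxyphenyl)-2-methoxybutane-1,3-dione (racemic) | COC(C(C)=O)C(=O)c1ccc(OC)cc1OC | intermediate
5 | (E)-5-(dimethylamino)-1-(2,4-dimethoxyphenyl)-2-methoxypent-4-ene-1,3-dione (racemic, not isolated) | COC(C(=O)/C=C/N(C)C)C(=O)c1ccc(OC)cc1OC | intermediate
6 | 2-(2,4-dimethoxyphenyl)-3-methoxy-4H-pyran-4-one | COc1ccc(-c2occc(=O)c2OC)c(OC)c1 | intermediate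
7 | bis[6-(2,4-dimethoxyphenyl)-5-methoxy-4-oxo-4H-pyran-2-yl]zinc (MgCl2/LiCl complex, not isolated) | COc1ccc(-c2oc([Zn]c3cc(=O)c(OC)c(-c4ccc(OC)cc4OC)o3)cc(=O)c2OC)c(OC)c1 | intermediate
8 | 2-(2,4-dimethoxyphenyl)-6-iodo-3-methoxy-4H-pyran-4-one | COc1ccc(-c2oc(I)cc(=O)c2OC)c(OC)c1 | intermediate
9 | dimethyl squarate (3,4-dimethoxycyclobut-3-ene-1,2-dione) | COC1=C(OC)C(=O)C1=O | starting material
10 | 4-hydroxy-2,3-dimethoxycyclobut-2-en-1-one (racemic, not isolated) | COC1=C(OC)C(O)C1=O | intermediate
11 | 3-methoxycyclobut-3-ene-1,2-dione | COC1=CC(=O)C1=O | intermediate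
12 | chlorido[6-(2,4-dimethoxyphenyl)-5-methoxy-4-oxo-4H-pyran-2-yl]magnesium (LiCl complex, not isolated) | COc1ccc(-c2oc([Mg]Cl)cc(=O)c2OC)c(OC)c1 | intermediate
13 | 4-[6-(2,4-dimethoxyphenyl)-5-methoxy-4-oxo-4H-pyran-2-yl]-4-hydroxy-3-methoxycyclobut-2-en-1-one (racemic) | COC1=CC(=O)C1(O)c1cc(=O)c(OC)c(-c2ccc(OC)cc2OC)o1 | intermediate
14 | 4-[6-(2,4-dimethoxyphenyl)-5-methoxy-4-oxo-4H-pyran-2-yl]-3,4-dimethoxycyclobut-2-en-1-one (racemic) | COC1=CC(=O)C1(OC)c1cc(=O)c(OC)c(-c2ccc(OC)cc2OC)o1 | intermediate
15 | (3Z)-4-[6-(2,4-dimethoxyphenyl)-5-methoxy-4-oxo-4H-pyran-2-yl]-3,4-dimethoxybuta-1,3-dien-1-one (not isolated) | O=C=C/C(OC)=C(/OC)c1cc(=O)c(OC)c(-c2ccc(OC)cc2OC)o1 | intermediate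
16 | 2-(2,4-dimethoxyphenyl)-3,7,8-trimethoxy-4aH-chromene-4,5-dione (racemic, not isolated) | COc1ccc(C2=C(OC)C(=O)C3C(=O)C=C(OC)C(OC)=C3O2)c(OC)c1 | intermediate
17 | 5-hydroxy-3,7,8,2',4'-pentamethoxyflavone | COc1ccc(-c2oc3c(OC)c(OC)cc(O)c3c(=O)c2OC)c(OC)c1 | target

**Count**

Total steps: 8. Longest linear sequence: 7 steps (steps 1, 2, 3, 4, 6, 7, 8); step 5 is a one-step side branch.

**Steps most likely to fail**

1. Step 8 (bears the label). The dienylketene may fail to close onto the carbonyl-deactivated pyranone C5 and instead dimerise, acylate the product phenol or be captured by adventitious water. The fallback uses known flavone chemistry and builds ring C last; it sets out from 2 and comes back to the route at 17.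
   - Friedel–Crafts acylation of commercial 1,2,3,5-tetramethoxybenzene with 2 and AlCl3 should give 2-methoxy-1-(2,3,4,6-tetramethoxyphenyl)ethan-1-one F1.
   - The Lewis acid should demethylate F1 in the same flask at the flanked ortho-methoxy group to 1-(2-hydroxy-3,4,6-trimethoxyphenyl)-2-methoxyethan-1-one F2.
   - O-Aroylation with 2,4-dimethoxybenzoyl chloride in pyridine should give 2-(2-methoxyacetyl)-3,5,6-trimethoxyphenyl 2,4-dimethoxybenzoate F3.
   - Baker–Venkataraman rearrangement (KOH, pyridine) should give 1-(2,4-dimethoxyphenyl)-3-(2-hydroxy-3,4,6-trimethoxyphenyl)-2-methoxypropane-1,3-dione F4.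
   - Acid cyclodehydration (H2SO4, AcOH) should give 3,5,7,8,2',4'-hexamethoxyflavone F5.
   - Chelation-controlled cleavage of the 5-methoxy group peri to the carbonyl (BCl3, CH2Cl2, −78 to 0 °C) should then give 17.

2. Step 6. The isopropyl Grignard reagent may displace iodide by addition–elimination at C6 instead of exchanging, the magnesiated pyranone may condense with itself, or the nucleophile may attack the wrong carbonyl of 11 or deprotonate it. The fallback generates the nucleophile by C–H metalation and softens it; it sets out from 6 and comes back at 13.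
   - Kinetic deprotonation of 6 with LiTMP in THF at −78 °C, α to the ring oxygen as known for chromones, should give [6-(2,4-dimethoxyphenyl)-5-methoxy-4-oxo-4H-pyran-2-yl]lithium F6.
   - Transmetalation with anhydrous CeCl3 should give dichlorido[6-(2,4-dimethoxyphenyl)-5-methoxy-4-oxo-4H-pyran-2-yl]cerium F7, a weakly basic organocerium that adds strictly 1,2.
   - Addition of F7 to 11 at −78 °C should give 13.

3. Step 7. Methylation of the hindered tertiary alcohol may stall, the cyclobutenol may ring-open under the conditions, or the pyranone carbonyl oxygen may be alkylated. The fallback moves the methylation after ring formation; it sets out from 13 and comes back at 17.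
   - Thermolysis of unprotected 13 (degassed toluene, 110 °C, under argon), a Moore ring expansion of a 4-hydroxycyclobutenone, should give 5,8-dihydroxy-3,7,2',4'-tetramethoxyflavone F8.
   - Methylation of F8 with one equivalent of MeI and K2CO3 in acetone at rt should occur only at the 8-hydroxyl and give 17, because the 5-hydroxyl is held in a hydrogen bond to the C4 carbonyl and is unreactive under these conditions.

**Further compounds**

F1 | step 8 | 2-methoxy-1-(2,3,4,6-tetramethoxyphenyl)ethan-1-one | COCC(=O)c1c(OC)c(OC)c(OC)cc1OC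
F2 | step 8 | 1-(2-hydroxy-3,4,6-trimethoxyphenyl)-2-methoxyethan-1-one | COCC(=O)c1c(O)c(OC)c(OC)cc1OC
F3 | step 8 | 2-(2-methoxyacetyl)-3,5,6-trimethoxyphenyl 2,4-dimethoxybenzoate | COCC(=O)c1c(OC(=O)c2ccc(OC)cc2OC)c(OC)c(OC)cc1OC
F4 | step 8 | 1-(2,4-dimethoxyphenyl)-3-(2-hydroxy-3,4,6-trimethoxyphenyl)-2-methoxypropane-1,3-dione (racemic) | COC(C(=O)c1ccc(OC)cc1OC)C(=O)c1c(O)c(OC)c(OC)cc1OC
F5 | step 8 | 3,5,7,8,2',4'-hexamethoxyflavone | COc1ccc(-c2oc3c(OC)c(OC)cc(OC)c3c(=O)c2OC)c(OC)c1
F6 | step 6 | [6-(2,4-dimethoxyphenyl)-5-methoxy-4-oxo-4H-pyran-2-yl]lithium | COc1ccc(-c2oc([Li])cc(=O)c2OC)c(OC)c1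
F7 | step 6 | dichlorido[6-(2,4-dimethoxyphenyl)-5-methoxy-4-oxo-4H-pyran-2-yl]cerium | COc1ccc(-c2oc([Ce](Cl)Cl)cc(=O)c2OC)c(OC)c1
F8 | step 7 | 5,8-dihydroxy-3,7,2',4'-tetramethoxyflavone | COc1ccc(-c2oc3c(O)c(OC)cc(O)c3c(=O)c2OC)c(OC)c1
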